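**Retrosynthetic overview**

1. The γ-lactone is closed last by C7–O/C8–O bond formation: carboxylate-directed syn-dihydroxylation of the C7=C8 bond of (5Z,7Z)-dienyl acid 33, lactonisation, then C17 equilibration.
2. Acid 33 comes from the ten-membered α-siloxy ketone 23 through its Z-dienyl triflate and a propionate zinc enolate (C8–C17).
3. The ten-membered ring is closed at C7–C8 by intramolecular allylic alkylation of a nitronate (nitro = masked C8 ketone); C8–C9 comes from an asymmetric Henry reaction.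
4. C1–C2 comes from an aldol of the ring enolate with an aldehyde cut from neryl acetate; C14 is set by 1,3-anti hydride delivery.
5. The cyclohexane is made first by Diels–Alder reaction of siloxydiene 4 with 2-bromoacrolein (C10, C11), then bromohydrin to 11,20-epoxide. Ring order: cyclohexane, epoxide, ten-membered ring, lactone.

Assumptions: briarane numbering of the target (C15 = methyl on C1, C16 = methyl on C5, C18 = methyl on C17, C19 = lactone carbonyl, C20 = epoxide CH2) locates atoms in all intermediates. Where C8 or C17 is an epimer mixture the SMILES leaves that centre undefined. 2-Bromoacrolein is made fresh because it does not keep.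

**Route**

Step 1
Reactants: 1 glycolaldehyde dimer; 2 3-(triphenylphosphoranylidene)butan-2-one
Product: 3 (E)-5-hydroxy-3-methylpent-3-en-2-one
Conditions: THF, reflux
Reagents that add atoms: none
Why: Wittig olefination of the open-chain aldehyde (in equilibrium with the dimer) by a stabilised ylide gives the E-enone.

Step 2
Reactants: 3 (E)-5-hydroxy-3-methylpent-3-en-2-one
Product: 4 (E)-3-methyl-2,5-bis(triethylsilyloxy)penta-1,3-diene
Conditions: Et3SiOSO2CF3 (2.3 equiv), Et3N, CH2Cl2, −78 → 0 °C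
Reagents that add atoms: triethylsilyl trifluoromethanesulfonate, CC[Si](CC)(CC)OS(=O)(=O)C(F)(F)F
Why: Soft enolisation of the methyl ketone gives the kinetic 2-siloxy-1,3-diene (silyl enol ether formation) while the primary alcohol is silylated in the same operation; the E alkene is kept.

Step 3
Reactants: 5 acrolein
Product: 7 2-bromoacrolein, via 2,3-dibromopropanal 6 (not isolated)
Conditions: Br2, CH2Cl2, −78 °C; then Et3N, 0 °C
Reagents that add atoms: bromine, BrBr
Why: Bromine addition to the alkene followed by E1cB loss of HBr gives the α-bromo enal (addition–elimination).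

Step 4
Reactants: 4 (E)-3-methyl-2,5-bis(triethylsilyloxy)penta-1,3-diene; 7 2-bromoacrolein
Product: 8 1-bromo-3-methyl-4-(triethylsilyloxy)-2-[(triethylsilyloxy)methyl]cyclohex-3-ene-1-carbaldehyde, Br cis to CH2OSiEt3 (C11 and C10)
Conditions: (R)-3,3-diphenyl-1-(2-methylphenyl)tetrahydro-1H,3H-pyrrolo[1,2-c][1,3,2]oxazaborole·HN(SO2CF3)2 (20 mol%), CH2Cl2, −78 °C
Reagents that add atoms: none
Why: Enantioselective Diels–Alder reaction under chiral oxazaborolidinium catalysis: the 2-siloxy group directs the "para" orientation (C10–C11 and C12–C13 bonds), the formyl-exo/bromine-endo approach usual for 2-bromoacrolein puts Br cis to the C10 side chain, and the catalyst enantiomer is the one that gives the C10 configuration drawn (the antipodal catalyst is used if the facial sense is reversed).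

Step 5
Reactants: 8 Diels–Alder bromo-aldehyde
Product: 10 5-methyl-6-(triethylsilyloxy)-4-[(triethylsilyloxy)methyl]-1-oxaspiro[2.5]oct-5-ene (epoxide O trans to the C10 side chain), via bromohydrin 9 (not isolated)
Conditions: NaBH4, EtOH, −20 °C; then 1,8-diazabicyclo[5.4.0]undec-7-ene (DBU), 0 °C → rt
Reagents that add atoms: none
Why: Hydride reduction of the aldehyde and intramolecular Williamson (SN2) closure onto the tertiary bromide with inversion at C11 put the epoxide oxygen trans and C20 cis to the C10 side chain, as in the target.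

Step 6
Reactants: 11 neryl acetate
Product: 13 (2Z)-3-methyl-6-oxohex-2-en-1-yl acetate, via ozonide 12 (not isolated)
Conditions: O3 (1.0 equiv), CH2Cl2, pyridine (cat.), −78 °C; then Me2S, −78 °C → rt
Reagents that add atoms: ozone, O=[O+][O-]
Why: Ozonolysis is selective for the electron-rich 6,7-alkene over the 2,3-alkene deactivated by the allylic acetate, so the Z-trisubstituted alkene (C5=C6 of the target) survives.

Step 7
Reactants: 10 spiro-epoxide silyl enol ether; 13 (2Z)-3-methyl-6-oxohex-2-en-1-yl acetate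
Product: 15 5-[(1S,4Z)-6-acetoxy-1-hydroxy-4-methylhex-4-en-1-yl]-5-methyl-4-[(triethylsilyloxy)methyl]-1-oxaspiro[2.5]octan-6-one, via lithium enolate 14 (not isolated)
Conditions: MeLi (1.05 equiv), THF, 0 °C; then 13, −78 °C; aq. NH4Cl
Reagents that add atoms: none
Why: MeLi cleaves the silyl enol ether to the regiodefined tetrasubstituted lithium enolate, which undergoes aldol addition anti to the C10 substituent (C1 quaternary, C2 chain trans to C9) through a closed Zimmerman–Traxler transition state that places the C2 hydroxyl syn to the C1 methyl (2S).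

Step 8
Reactants: 15 aldol adduct
Product: 16 C2 acetate/C14 alcohol: 5-[(1S,4Z)-1,6-diacetoxy-4-methylhex-4-en-1-yl]-5-methyl-4-[(triethylsilyloxy)methyl]-1-oxaspiro[2.5]octan-6-ol (14S)
Conditions: MeCHO (8 equiv), SmI2 (30 mol%), THF, −10 °C
Reagents that add atoms: acetaldehyde, CC=O
Why: Evans–Tishchenko reduction: the samarium-bound hemiacetal delivers hydride intramolecularly to C14, giving the 1,3-anti diol (14S) and leaving the C2 oxygen as its acetate.

Step 9
Reactants: 16 C2 acetate/C14 alcohol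
Product: 17 2,7,14-triacetate with C9 triethylsilyl ether
Conditions: Ac2O, pyridine, 4-(dimethylamino)pyridine (DMAP, cat.), CH2Cl2, rt
Reagents that add atoms: acetic anhydride, CC(=O)OC(C)=O
Why: DMAP-catalysed acylation of the hindered secondary C14 alcohol; no stereocentre is touched.

Step 10
Reactants: 17 triacetate silyl ether
Product: 18 C9 aldehyde (2,7,14-triacetate)
Conditions: (COCl)2, DMSO, CH2Cl2, −78 → −35 °C; then Et3N, −78 → 0 °C
Reagents that add atoms: none
Why: Swern conditions oxidise a primary triethylsilyl ether directly to the aldehyde (activated-DMSO oxidation), and the cold amine step avoids enolisation of the β,γ-epoxy aldehyde.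

Step 11
Reactants: 18 C9 aldehyde; 19 nitromethane
Product: 20 (9S)-9-hydroxy-8-nitro compound
Conditions: Cu(OAc)2·H2O (10 mol%), 2,2'-(propane-2,2-diyl)bis(3a,8a-dihydro-8H-indeno[1,2-d]oxazole) (S-selective antipode, 11 mol%), MeNO2 (10 equiv), EtOH, 0 °C → rt
Reagents that add atoms: none
Why: Catalytic asymmetric Henry (nitroaldol) reaction: the weakly basic divalent copper acetate–bis(oxazoline) catalyst directs the nitronate to the Re face of C9 (9S) without enolising the aldehyde.

Step 12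
Reactants: 20 nitro alcohol
Product: 21 C9 triethylsilyl ether of 20
Conditions: Et3SiCl, imidazole, DMAP (cat.), DMF, 0 °C
Reagents that add atoms: chlorotriethylsilane, CC[Si](Cl)(CC)CC
Why: Silylation with the chloride (a silyl triflate would rearrange the epoxide) blocks retro-Henry reaction and later oxidation of C9–OH.

Step 13
Reactants: 21 silylated nitro acetate
Product: 22 ten-membered 8-nitro compound (2,14-diacetate, 9-OSiEt3, 11,20-epoxide, 5Z; C8 epimers)
Conditions: Pd(PPh3)4 (10 mol%), DBU (1.5 equiv), THF, 55 °C, 2 mM, syringe-pump addition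
Reagents that add atoms: none
Why: Intramolecular Tsuji–Trost allylic alkylation: zerovalent palladium ionises the allylic acetate and the soft nitronate carbon attacks the unhindered C7 terminus under high dilution, closing the ten-membered ring with retention of the 5Z geometry; the new C8 centre is removed in step 14.

Step 14
Reactants: 22 ten-membered nitro compound
Product: 23 ten-membered C8 ketone (2,14-diacetate, 9-OSiEt3, 11,20-epoxide, 5Z)
Conditions: (n-Pr4N)RuO4 (10 mol%), N-methylmorpholine N-oxide (3 equiv), K2CO3 (1.2 equiv), 4 Å MS, MeCN, rt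
Reagents that add atoms: N-methylmorpholine N-oxide, C[N+]1([O-])CCOCC1
Why: Oxidative Nef reaction of the potassium nitronate with perruthenate/N-oxide gives the ketone under near-neutral conditions that spare epoxide, acetates, alkene and silyl ether.

Step 15
Reactants: 23 ten-membered ketone
Product: 25 (5Z,7E)-dienyl triflate (C7=C8–OSO2CF3, C6 cis to C9), via potassium dienolate 24 (not isolated)
Conditions: KN(SiMe3)2, THF, −78 °C; then PhN(SO2CF3)2, −78 → −20 °C
Reagents that add atoms: N-phenylbis(trifluoromethanesulfonimide), O=S(=O)(N(c1ccccc1)S(=O)(=O)C(F)(F)F)C(F)(F)F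
Why: Kinetic deprotonation at the doubly activated allylic C7 gives the dienolate, whose cis (in-ring) geometry is the one the ten-membered ring accommodates, and O-sulfonylation gives the enol triflate.

Step 16
Reactants: 26 2-bromopropanoyl bromide; 27 2-(trimethylsilyl)ethanol
Product: 28 2-(trimethylsilyl)ethyl 2-bromopropanoate (racemic)
Conditions: pyridine, CH2Cl2, 0 °C
Reagents that add atoms: none
Why: Acylation of the alcohol by the acid bromide (esterification).

Step 17
Reactants: 25 dienyl triflate; 28 2-(trimethylsilyl)ethyl 2-bromopropanoate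
Product: 30 (5Z,7Z)-dienyl ester with C8–C17 bond (9-OSiEt3; C17 epimers), via bromozinc ester enolate 29 (not isolated)
Conditions: Zn dust (Me3SiCl-activated), THF, rt; then 25, Pd(PPh3)4 (5 mol%), THF, 45 °C
Reagents that add atoms: none
Why: Zinc insertion gives the Reformatsky reagent, which undergoes palladium-catalysed Negishi cross-coupling with the enol triflate with retention of alkene geometry; C17 is formed unselectively and corrected in step 20.

Step 18
Reactants: 30 dienyl ester silyl ether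
Product: 32 2,9,14-triacetate dienyl ester, via C9 alcohol 31 (not isolated)
Conditions: Et3N·3HF, THF, 0 °C → rt; then pyridine, Ac2O, DMAP (cat.), 0 °C
Reagents that add atoms: acetic anhydride, CC(=O)OC(C)=O
Why: Near-neutral fluoride desilylation followed by acetylation in the same flask caps the C9 alcohol before it can lactonise onto the ester (silyl ether cleavage, acylation).

Step 19
Reactants: 32 triacetate dienyl ester
Product: 33 (5Z,7Z)-dienyl carboxylic acid (2,9,14-triacetate, 11,20-epoxide; C17 epimers)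
Conditions: (Me2N)3S+ Me3SiF2−, DMF, 0 °C; aq. NaH2PO4
Reagents that add atoms: none
Why: Fluoride-induced β-elimination of the 2-(trimethylsilyl)ethyl ester frees the acid without touching acetates or epoxide.

Step 20
Reactants: 33 dienyl carboxylic acid
Product: 36 junceellolide K, via dihydroxy acid 34 (not isolated), via 17-epimeric lactones 35 (not isolated)
Conditions: [Mn2(μ-O)3(tmtacn)2](PF6)2 (3 mol%; tmtacn = 1,4,7-trimethyl-1,4,7-triazacyclononane), 50% H2O2 (1.5 equiv, slow addition), MeCN/H2O 9:1, 0 °C; aq. citric acid work-up, toluene, 40 °C; then DBU (20 mol%), toluene, 40 °C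
Reagents that add atoms: hydrogen peroxide, OO
Why: Proposed new method: substrate-carboxylate-directed manganese-catalysed syn-dihydroxylation, in which the acid of 33 takes the place of the carboxylic acid co-ligand of the dimanganese–tmtacn/H2O2 system, so the carboxylate-bridged oxidant is held two atoms from C8 and delivers both oxygens in one syn event to C7=C8 rather than C5=C6, on the face anti to C10 that allylic 1,3-strain (C9–H eclipsing the diene) and the ring leave open, which gives 7S,8S; the cis C7–OH is the only hydroxyl able to close a γ-lactone (O9 is acetylated, O8 would give a β-lactone) and DBU equilibrates C17 to the isomer with methyl anti to C9 (17R); closest known reaction type: carboxylic-acid-promoted manganese–triazacyclononane cis-dihydroxylation of alkenes with H2O2, and carboxylate-directed oxidation by non-heme manganese and iron catalysts.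

**Compound list**

1 | glycolaldehyde dimer (1,4-dioxane-2,5-diol) | OC1COC(O)CO1 | starting material
2 | 3-(triphenylphosphoranylidene)butan-2-one | CC(=O)C(C)=P(c1ccccc1)(c1ccccc1)c1ccccc1 | starting material
3 | (E)-5-hydroxy-3-methylpent-3-en-2-one | CC(=O)/C(C)=C/CO | intermediate
4 | (E)-3-methyl-2,5-bis(triethylsilyloxy)penta-1,3-diene | C=C(O[Si](CC)(CC)CC)/C(C)=C/CO[Si](CC)(CC)CC | intermediate
5 | acrolein | C=CC=O | starting material
6 | 2,3-dibromopropanal | BrCC(Br)C=O | intermediate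
7 | 2-bromoacrolein | C=C(Br)C=O | intermediate
8 | 1-bromo-3-methyl-4-(triethylsilyloxy)-2-[(triethylsilyloxy)methyl]cyclohex-3-ene-1-carbaldehyde, Br cis to CH2OSiEt3 | CC[Si](CC)(CC)OC1=C(C)[C@@H](CO[Si](CC)(CC)CC)[C@](Br)(C=O)CC1 | intermediate
9 | bromohydrin: [1-bromo-3-methyl-4-(triethylsilyloxy)-2-[(triethylsilyloxy)methyl]cyclohex-3-en-1-yl]methanol | CC[Si](CC)(CC)OC1=C(C)[C@@H](CO[Si](CC)(CC)CC)[C@](Br)(CO)CC1 | intermediate
10 | 5-methyl-6-(triethylsilyloxy)-4-[(triethylsilyloxy)methyl]-1-oxaspiro[2.5]oct-5-ene, epoxide O trans to the C4 substituent | CC[Si](CC)(CC)OC1=C(C)[C@@H](CO[Si](CC)(CC)CC)[C@]2(CC1)CO2 | intermediate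
11 | neryl acetate, (2Z)-3,7-dimethylocta-2,6-dien-1-yl acetate | CC(C)=CCC/C(C)=C\COC(C)=O | starting material
12 | ozonide: (2Z)-5-(3,3-dimethyl-1,2,4-trioxolan-5-yl)-3-methylpent-2-en-1-yl acetate | CC(=O)OC/C=C(C)\CCC1OOC(C)(C)O1 | intermediate
13 | (2Z)-3-methyl-6-oxohex-2-en-1-yl acetate | CC(=O)OC/C=C(C)\CCC=O | intermediate
14 | lithium enolate: lithium 5-methyl-4-[(triethylsilyloxy)methyl]-1-oxaspiro[2.5]oct-5-en-6-olate | [Li]OC1=C(C)[C@@H](CO[Si](CC)(CC)CC)[C@]2(CC1)CO2 | intermediate
15 | aldol adduct: 5-[(1S,4Z)-6-acetoxy-1-hydroxy-4-methylhex-4-en-1-yl]-5-methyl-4-[(triethylsilyloxy)methyl]-1-oxaspiro[2.5]octan-6-one; side chain trans to CH2OSiEt3 | CC(=O)OC/C=C(C)\CC[C@H](O)[C@@]1(C)C(=O)CC[C@]2(CO2)[C@@H]1CO[Si](CC)(CC)CC | intermediate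
16 | C2 acetate, C14 alcohol (1,3-anti) of 15 | CC(=O)OC/C=C(C)\CC[C@H](OC(C)=O)[C@@]1(C)[C@@H](O)CC[C@]2(CO2)[C@@H]1CO[Si](CC)(CC)CC | intermediate
17 | 2,7,14-triacetate with C9 triethylsilyl ether | CC(=O)OC/C=C(C)\CC[C@H](OC(C)=O)[C@@]1(C)[C@@H](OC(C)=O)CC[C@]2(CO2)[C@@H]1CO[Si](CC)(CC)CC | intermediate
18 | C9 aldehyde, 2,7,14-triacetate | CC(=O)OC/C=C(C)\CC[C@H](OC(C)=O)[C@@]1(C)[C@@H](OC(C)=O)CC[C@]2(CO2)[C@@H]1C=O | intermediate
19 | nitromethane | C[N+](=O)[O-] | starting material
20 | (9S)-9-hydroxy-8-nitro compound, 2,7,14-triacetate | CC(=O)OC/C=C(C)\CC[C@H](OC(C)=O)[C@@]1(C)[C@@H](OC(C)=O)CC[C@]2(CO2)[C@@H]1[C@H](O)C[N+](=O)[O-] | intermediate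
21 | C9 triethylsilyl ether of 20 | CC(=O)OC/C=C(C)\CC[C@H](OC(C)=O)[C@@]1(C)[C@@H](OC(C)=O)CC[C@]2(CO2)[C@@H]1[C@H](O[Si](CC)(CC)CC)C[N+](=O)[O-] | intermediate
22 | ten-membered 8-nitro compound: bicyclo[8.4.0]tetradec-5Z-ene core, 1-Me, 5-Me, 2,14-diacetoxy, 9-OSiEt3, 11,20-spiro-epoxide; C1, C2, C9, C10, C11, C14 as in target, C8 epimers | CC(=O)O[C@H]1CC/C(C)=C\CC([N+](=O)[O-])[C@@H](O[Si](CC)(CC)CC)[C@H]2[C@]3(CC[C@H](OC(C)=O)[C@]12C)CO3 | intermediate
23 | ten-membered C8 ketone, otherwise as 22 | CC(=O)O[C@H]1CC/C(C)=C\CC(=O)[C@@H](O[Si](CC)(CC)CC)[C@H]2[C@]3(CC[C@H](OC(C)=O)[C@]12C)CO3 | intermediate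
24 | potassium (5Z,7E)-dienolate of 23 | CC(=O)O[C@H]1CC/C(C)=C\C=C(O[K])/[C@@H](O[Si](CC)(CC)CC)[C@H]2[C@]3(CC[C@H](OC(C)=O)[C@]12C)CO3 | intermediate
25 | (5Z,7E)-dienyl triflate, C8–OSO2CF3, C6 cis to C9 | CC(=O)O[C@H]1CC/C(C)=C\C=C(OS(=O)(=O)C(F)(F)F)/[C@@H](O[Si](CC)(CC)CC)[C@H]2[C@]3(CC[C@H](OC(C)=O)[C@]12C)CO3 | intermediate
26 | 2-bromopropanoyl bromide | CC(Br)C(Br)=O | starting material
27 | 2-(trimethylsilyl)ethanol | C[Si](C)(C)CCO | starting material
28 | 2-(trimethylsilyl)ethyl 2-bromopropanoate | CC(Br)C(=O)OCC[Si](C)(C)C | intermediate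
29 | bromozinc enolate (Reformatsky reagent) of 28 | CC([Zn]Br)C(=O)OCC[Si](C)(C)C | intermediate
30 | (5Z,7Z)-dienyl 2-(trimethylsilyl)ethyl ester, 9-OSiEt3, C17 epimers | CC(=O)O[C@H]1CC/C(C)=C\C=C(C(C)C(=O)OCC[Si](C)(C)C)/[C@@H](O[Si](CC)(CC)CC)[C@H]2[C@]3(CC[C@H](OC(C)=O)[C@]12C)CO3 | intermediate
31 | C9 alcohol of 30 | CC(=O)O[C@H]1CC/C(C)=C\C=C(C(C)C(=O)OCC[Si](C)(C)C)/[C@@H](O)[C@H]2[C@]3(CC[C@H](OC(C)=O)[C@]12C)CO3 | intermediate
32 | 2,9,14-triacetate dienyl 2-(trimethylsilyl)ethyl ester | CC(=O)O[C@H]1CC/C(C)=C\C=C(C(C)C(=O)OCC[Si](C)(C)C)/[C@@H](OC(C)=O)[C@H]2[C@]3(CC[C@H](OC(C)=O)[C@]12C)CO3 | intermediate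
33 | 2,9,14-triacetate (5Z,7Z)-dienyl carboxylic acid, C17 epimers | CC(=O)O[C@H]1CC/C(C)=C\C=C(C(C)C(O)=O)/[C@@H](OC(C)=O)[C@H]2[C@]3(CC[C@H](OC(C)=O)[C@]12C)CO3 | intermediate
34 | (7S,8S)-7,8-dihydroxy acid, C17 epimers | CC(=O)O[C@H]1CC/C(C)=C\[C@H](O)[C@@](O)(C(C)C(O)=O)[C@@H](OC(C)=O)[C@H]2[C@]3(CC[C@H](OC(C)=O)[C@]12C)CO3 | intermediate
35 | 17-epimeric mixture of junceellolide K | CC(=O)O[C@H]1CC/C(C)=C\[C@@H]2OC(=O)C(C)[C@@]2(O)[C@@H](OC(C)=O)[C@H]2[C@]3(CC[C@H](OC(C)=O)[C@]12C)CO3 | intermediate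
36 | junceellolide K (1S,2S,5Z,7S,8S,9S,10S,11R,14S,17R) | CC(=O)O[C@H]1CC/C(C)=C\[C@@H]2OC(=O)[C@H](C)[C@@]2(O)[C@@H](OC(C)=O)[C@H]2[C@]3(CC[C@H](OC(C)=O)[C@]12C)CO3 | target

**Count and risks**

Total steps: 20. Longest linear sequence: 17 (steps 1, 2, 4, 5, 7 to 15, 17 to 20).

Most likely to fail, step 20 (the new carboxylate-directed syn-dihydroxylation; epoxidation or attack at C5=C6 would compete). The fallback builds the lactone from the ketone by known reactions and sets out from 23. KN(SiMe3)2 followed by 2-(phenylsulfonyl)-3-phenyloxaziridine hydroxylates the dienolate at C7 on the open face to give the 7-hydroxy ketone F1. Acylation with 26 and pyridine gives the 7-O-(2-bromopropanoyl) ketone F2. SmI2 in THF at −78 °C then closes the ring by intramolecular Reformatsky aldol onto C8, giving the 8-hydroxy-7,19-lactone silyl ether F3, with the lactone regiochemistry fixed by construction. Et3N·3HF gives the C9 alcohol F4, and Ac2O/DMAP brings the material back to the route at 35, which DBU converts to 36.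

Second, step 13 (ten-membered ring closure by nitronate allylation; oligomerisation or loss of silanol from the nitronate). The fallback moves the ring-closing bond to C8–C9 and sets out from 17. Intermolecular Tsuji–Trost alkylation of the allylic acetate with nitromethane (Pd(PPh3)4, DBU, MeNO2/THF) gives the homologated nitro compound F5. Swern oxidation of the primary silyl ether gives the nitro aldehyde F6. An intramolecular Henry reaction under high dilution (Cu(OAc)2·H2O/bis(oxazoline) or catalytic tetramethylguanidine) gives the ten-membered nitro alcohol F7, and Et3SiCl/imidazole returns to 22.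

Third, step 7 (quaternary aldol with an enolisable aldehyde; proton transfer and C2 selectivity). The fallback sets out from 10 and uses a non-enolisable acceptor with later chain extension. Enolate 14 is trapped with acrolein 5 to give the vinyl carbinol F8. Evans–Tishchenko reduction (MeCHO, SmI2) gives the C2 acetate/C14 alcohol F9, and Ac2O/DMAP gives the diacetate F10. Hydroboration with 9-borabicyclo[3.3.1]nonane gives the alkylborane F11, which is cross-coupled (B-alkyl Suzuki–Miyaura, PdCl2(dppf), K3PO4, THF/DMF/H2O) with (Z)-3-iodobut-2-en-1-yl acetate F12 (from commercial (Z)-3-iodobut-2-en-1-ol and Ac2O) to come back to the route at 17.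

**Further compounds**

F1 | step 20 | 7-hydroxy C8 ketone (9-OSiEt3, 2,14-diacetate) | CC(=O)O[C@H]1CC/C(C)=C\[C@H](O)C(=O)[C@@H](O[Si](CC)(CC)CC)[C@H]2[C@]3(CC[C@H](OC(C)=O)[C@]12C)CO3
F2 | step 20 | 7-O-(2-bromopropanoyl) C8 ketone | CC(=O)O[C@H]1CC/C(C)=C\[C@H](OC(=O)C(C)Br)C(=O)[C@@H](O[Si](CC)(CC)CC)[C@H]2[C@]3(CC[C@H](OC(C)=O)[C@]12C)CO3
F3 | step 20 | 8-hydroxy-7,19-lactone with 9-OSiEt3, C17 epimers | CC(=O)O[C@H]1CC/C(C)=C\[C@@H]2OC(=O)C(C)[C@@]2(O)[C@@H](O[Si](CC)(CC)CC)[C@H]2[C@]3(CC[C@H](OC(C)=O)[C@]12C)CO3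
F4 | step 20 | 8,9-dihydroxy-7,19-lactone (9-deacetyl compound), C17 epimers | CC(=O)O[C@H]1CC/C(C)=C\[C@@H]2OC(=O)C(C)[C@@]2(O)[C@@H](O)[C@H]2[C@]3(CC[C@H](OC(C)=O)[C@]12C)CO3
F5 | step 13 | acyclic C8 nitro compound (C7–C8 bond made, 9-OSiEt3, 2,14-diacetate) | [O-][N+](=O)CC/C=C(C)\CC[C@H](OC(C)=O)[C@@]1(C)[C@@H](OC(C)=O)CC[C@]2(CO2)[C@@H]1CO[Si](CC)(CC)CC
F6 | step 13 | nitro aldehyde (C9 aldehyde of F5) | [O-][N+](=O)CC/C=C(C)\CC[C@H](OC(C)=O)[C@@]1(C)[C@@H](OC(C)=O)CC[C@]2(CO2)[C@@H]1C=O
F7 | step 13 | ten-membered 9-hydroxy-8-nitro compound | CC(=O)O[C@H]1CC/C(C)=C\CC([N+](=O)[O-])[C@@H](O)[C@H]2[C@]3(CC[C@H](OC(C)=O)[C@]12C)CO3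
F8 | step 7 | vinyl carbinol: 5-[(1S)-1-hydroxyprop-2-en-1-yl]-5-methyl-4-[(triethylsilyloxy)methyl]-1-oxaspiro[2.5]octan-6-one | C=C[C@H](O)[C@@]1(C)C(=O)CC[C@]2(CO2)[C@@H]1CO[Si](CC)(CC)CC
F9 | step 7 | C2 acetate, C14 alcohol of F8 | C=C[C@H](OC(C)=O)[C@@]1(C)[C@@H](O)CC[C@]2(CO2)[C@@H]1CO[Si](CC)(CC)CC
F10 | step 7 | 2,14-diacetate of the vinyl compound | C=C[C@H](OC(C)=O)[C@@]1(C)[C@@H](OC(C)=O)CC[C@]2(CO2)[C@@H]1CO[Si](CC)(CC)CC
F11 | step 7 | C4 alkylborane (9-borabicyclo[3.3.1]nonan-9-yl) from F10 | C3CCC4CCCC3B4CC[C@H](OC(C)=O)[C@@]1(C)[C@@H](OC(C)=O)CC[C@]2(CO2)[C@@H]1CO[Si](CC)(CC)CC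
F12 | step 7 | (Z)-3-iodobut-2-en-1-yl acetate | CC(=O)OC/C=C(C)\I
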